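**Assumption:** the stereocentre in the SMILES is (3R). Only the carbon-donating materials (1, 2, 4) are counted as starting materials; the chiral acid, Ti/Zn and Li/NH3 are reagents.

## Retrosynthetic overview

1. Kanzonol X (8) comes from hexacyclic pterocarpan 7 by one dissolving-metal operation. It cleaves the benzylic furan C–O bond (giving C4H2 and 2'-OH) and both dimethylchromene allylic C–O bonds (giving the two prenyl groups and 7-/4'-OH).
2. 7 comes from the bis-MOM (E)-stilbene 6 by one asymmetric cationic cascade. A MOM-derived oxocarbenium closes the pyran ring (Prins, C2–C3), and the resulting C4 cation is captured by the other aryl oxygen to close the furan ring. Two rings and both stereocentres form together.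
3. 6 comes from McMurry homocoupling of aldehyde 5, because both aryl halves of the target are the same 2,4-dioxygenated 3-prenylphenyl unit.
4. 5 comes from 2,4-dihydroxybenzaldehyde and prenal. The chromene ring places the masked prenyl group between the two oxygens and protects the para oxygen.
5. Ring order: dimethylpyran rings (step 1), then pyran and furan together (step 4). The furan and both dimethylpyran rings are opened in step 5.

## Route

**Step 1**
Reactants: 1, 2,4-dihydroxybenzaldehyde; 2, 3-methyl-2-butenal (prenal)
Product: 3, 5-hydroxy-2,2-dimethyl-2H-chromene-6-carbaldehyde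
Conditions: Ca(OH)2, MeOH, rt
Reagents that add atoms: 3-methyl-2-butenal (2), CC(C)=CC=O
Why: Base-mediated chromenylation (aldol-type C-alkylation at C3, dehydration to an o-quinone methide, oxa-6π electrocyclisation); the 2-OH is held by the H-bond to CHO, so attack occurs between the two oxygens and the ring closes through the 4-oxygen.

**Step 2**
Reactants: 3; 4, chloromethyl methyl ether (MOMCl)
Product: 5, 5-(methoxymethoxy)-2,2-dimethyl-2H-chromene-6-carbaldehyde
Conditions: MOMCl, iPr2NEt, DMAP (cat.), CH2Cl2, 0 °C → rt
Reagents that add atoms: MOMCl (4), COCCl
Why: Standard phenol O-alkylation (MOM protection); the MOM group later supplies the C2 methylene of the chroman ring.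

**Step 3**
Reactants: 5 (2 equiv)
Product: 6, (E)-1,2-bis[5-(methoxymethoxy)-2,2-dimethyl-2H-chromen-6-yl]ethene
Conditions: TiCl4, Zn, pyridine, THF, reflux
Reagents that add atoms: none
Why: McMurry reductive homocoupling of an aryl aldehyde gives the symmetric E-stilbene; pyridine buffers the Lewis acidity so the MOM acetals and chromene alkenes survive.

**Step 4 (key step)**
Reactants: 6
Product: 7, (6aR,11aR)-cis-pterocarpan bearing 2,2-dimethyl-2H-pyran rings fused at C3(O)/C4 and at C9(O)/C10 (hexacycle; 6a-H and 11a-H cis)
Conditions: chiral confined Brønsted acid (BINOL-derived IDPi, 5 mol%; antipode chosen by screening to give 6aR,11aR), CHCl3, 0.02 M, −40 → −20 °C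
Reagents that add atoms: none (the new CH2 is the substrate's own MOM carbon; CH2(OMe)2 is released)
Why: Proposed new method: the chiral acid ionises one aryl MOM acetal (loss of MeOH) to an aryloxymethyl oxocarbenium paired with the confined chiral anion; favoured 6-endo Prins attack by the distal stilbene carbon closes the pyran ring and sets C6a (the future C3) within the chiral ion pair; the resulting 2,4-dioxygenated benzylic cation is captured by the neighbouring MOM-ether oxygen, which sheds MeOCH2+ (returned with the MeOH as CH2(OMe)2, regenerating the acid) and closes the furan ring cis, the only feasible fusion; the chromene alkenes cannot be reached intramolecularly (a strained bridged ring would result) and no prenyl alkene is present to compete; closest known reactions are Lewis-acid MOM-ether Prins cyclisations, dealkylative aryl-ether capture of benzylic cations, and IDPi-catalysed asymmetric Prins and oxa-Pictet–Spengler reactions of formaldehyde-type oxocarbenium ions.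

**Step 5**
Reactants: 7
Product: 8, Kanzonol X, (3R)-7,2',4'-trihydroxy-8,3'-bis(3-methylbut-2-enyl)isoflavan
Conditions: Li (excess), NH3(l)/THF, −78 → −33 °C; then NH4Cl, pH 6–7 work-up
Reagents that add atoms: none (only hydrogen is added)
Why: Birch-type dissolving-metal cleavage of one benzylic aryl ether (pterocarpan to 2'-hydroxyisoflavan) and two allylic aryl ethers (2,2-dimethylchromene to o-prenylphenol, protonation at the benzylic carbon); the aryl–O–CH2 bond of the chroman and the phenoxide rings are not reduced without added alcohol, and C3 is untouched, so its configuration carries through from C6a of 7.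

## Compound list

1 | 2,4-dihydroxybenzaldehyde | O=Cc1ccc(O)cc1O | starting material
2 | 3-methyl-2-butenal (prenal) | CC(C)=CC=O | starting material
3 | 5-hydroxy-2,2-dimethyl-2H-chromene-6-carbaldehyde | O=Cc1ccc2OC(C)(C)C=Cc2c1O | intermediate
4 | chloromethyl methyl ether (MOMCl) | COCCl | starting material
5 | 5-(methoxymethoxy)-2,2-dimethyl-2H-chromene-6-carbaldehyde | COCOc1c(C=O)ccc2OC(C)(C)C=Cc12 | intermediate
6 | (E)-1,2-bis[5-(methoxymethoxy)-2,2-dimethyl-2H-chromen-6-yl]ethene | COCOc1c(/C=C/c2ccc3OC(C)(C)C=Cc3c2OCOC)ccc2OC(C)(C)C=Cc12 | intermediate
7 | (6aR,11aR)-3,4:9,10-bis(2,2-dimethylpyrano)-fused cis-pterocarpan | CC1(C)C=Cc2c(O1)ccc1c2OC[C@H]2c3ccc4OC(C)(C)C=Cc4c3O[C@@H]12 | intermediate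
8 | Kanzonol X, (3R)-7,2',4'-trihydroxy-8,3'-diprenylisoflavan | CC(C)=CCc1c(O)ccc([C@@H]2COc3c(ccc(O)c3CC=C(C)C)C2)c1O | target

## Summary

Total steps: 5. Longest linear sequence: 5.

Steps most likely to fail, each with one fallback:

1. **Step 4 (asymmetric Prins/etherification cascade).** The risks are low enantioselectivity, erosion through a transient isoflav-3-ene, and acid-mediated chromene side reactions. Fallback: run the cascade racemically with an achiral promoter (TMSOTf with 2,6-di-tert-butylpyridine, CH2Cl2, −78 °C) and resolve (±)-7 by preparative chiral-phase SFC, so stereocontrol comes from resolution.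
2. **Step 5 (triple reductive C–O cleavage).** The risks are incomplete opening of the furan ring once ring A is a phenoxide, and prenyl over-reduction via the conjugated isomer. Fallback: use Li/NH3 at −78 °C only for the two chromene openings. Then open the furan ring non-reductively at the metal: base-triggered expulsion of the 2'-aryloxide by the 7-phenoxide gives a para-quinone methide, trapped in situ by NaBH4 (aq. NaOH/EtOH, warm).
3. **Step 3 (McMurry coupling).** The risks are MOM loss or poor E/Z control under low-valent titanium. Fallback: build the stilbene by Wittig olefination. Reduce part of 5 to the benzyl alcohol, convert it to the benzylphosphonium salt, couple with 5, and isomerise to E with catalytic I2.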